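The earlier runs and the new flask were generated by integration for an exercise; the scatter is artificial.

One ratio reads 88.2% on the noon run: target plus isomer of the product found per mole of reagent fed, which I call the capture. A capture of one is the even case, where each mole of reagent makes one mole of product, and I measure the loss from there.

| flask | substrate | reagent | remark | time |
|---|---|---|---|---|
| winter | 0.10 M | 0.74 equiv (fed, over 30 h) | run made earlier |  |
| dusk | 0.10 M | 1.7 equiv (fed, over 30 h) | run made earlier |  |
| noon | 0.15 M | 1.1 equiv (fed, over 30 h) | run made earlier |  |
| flask | 0.10 M | 1.10 equiv (fed, over 30 h) |  | 15 d |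

| run | time / d | target / % | isomer of the product / % | substrate / % |
|---|---|---|---|---|
| winter | 2.50 | 55.0 | 16.8 | 27.3 |
| winter | 5.00 | 55.4 | 17.4 | 27.2 |
| winter | 6.00 | 55.2 | 16.4 | 27.7 |
| winter | 10.0 | 55.3 | 17.3 | 27.2 |
| dusk | 2.50 | 89.4 | 10.1 | 0.5 |
| dusk | 5.00 | 89.9 | 10.9 | 0 |
| dusk | 6.00 | 90.8 | 10.2 | 0 |
| dusk | 10.0 | 89.7 | 9.8 | 0 |
| noon | 2.50 | 82.9 | 14.2 | 3.7 |
| noon | 5.00 | 83.0 | 14.4 | 2.7 |
| noon | 6.00 | 83.0 | 13.3 | 1.6 |
| noon | 10.0 | 82.9 | 14.6 | 2.9 |

(standard deviation of a reading: 0.5 percentage points)

- the numbers in the tables scatter by 0.5 percentage points (one standard deviation)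
- what may be going on: substrate <-> tight pair; tight pair <-> loose pair; reagent + tight pair -> target; reagent + loose pair -> isomer of the product; 2 reagent -> self-condensation product

* the target standing at 15 d, as a percentage of the substrate charged
* the isomer of the product standing at 15 d, as a percentage of the substrate charged

I open the books on noon, using mean readings. Of the reagent fed, target holds 75.4% and the isomer of the product 12.8%. Noon's target stays flat from 2.50 d to 10.0 d with substrate still standing beside it, so I book no reagent as unspent. The remaining 11.8% I book to the self-condensation product, two reagent per turn. The winter run, fed 0.74 equiv, reads 97.6%, higher than noon.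

The flask matches noon in equivalents and dosing time, but its c(substrate) is 0.10 M against 0.15 M. I carry the capture over anyway, which books 97.1% into the two products. At noon's split that is 14.1% isomer of the product and 83.0% target.

The forecast says 82.3% target (80.5% to 84%) and 14% isomer of the product (13% to 15.2%), on the ground that “Flask has the same equivalents per hour as noon”. Its target is lower than mine.

The flask gives 81.6% target and 15.2% isomer of the product at 15 d.

    substrate ⇌ tight pair (K = 0.00260, k = 0.230 /h)
    tight pair ⇌ loose pair (K = 0.510, k = 5.30 /h)
    reagent + tight pair → target (k = 4400 /M/h)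
    reagent + loose pair → isomer of the product (k = 8700 /M/h)
    2 reagent → self-condensation product (k = 2.20 /M/h)

With 0% of its reagent left beside 3.2% substrate, reagent is the flask's limiting reagent despite its 1.10 equiv. The flask's capture is 88.0%, and its 0.00661 M of self-condensation product, at two reagent per turn, holds the other 12.0% of the reagent. A neighbour flask at 0.025 M of substrate, on the same equivalents, holds 74.3% target and 20.2% isomer of the product, a capture of 85.9%.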